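**Plan**

- Ring numbering: C1 carries the ester, C2 and C3 the hydroxyls. C4, C5 and C6 are bare CH positions, so the C4=C5 bond can be drawn from the ends of two terminal alkenes, and C1–C2–C3 maps onto a beta-keto ester whose second alpha-carbon bears oxygen.
- Retrosynthetic cuts, in order: O3–Si; the C1=C6 unsaturation (arene back to a cyclohexene beta-keto ester); ring bond C4=C5 (metathesis); C1–C6 (allylation); C1–C2 (decarboxylative Claisen); the acyl C–O bond of the ester (Meldrum's acid alcoholysis); C12–C13 of the alkyl chain (copper-catalysed coupling).
- Forward: the C18 alcohol is made first, converted into its malonic half-ester, acylated by O-silylated 2-hydroxybut-3-enoic acid and C-allylated. The only ring then arises by ring-closing metathesis of this acyclic diene, is aromatised by selenoxide elimination and tautomerisation, and is desilylated.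
- Stereochemistry: the target has no stereocentre. The hydroxy ester is used as the racemate, the centres at C1 and C3 are carried as mixtures and disappear when the ring becomes aromatic.

Key step: step 7

**Route**

Step 1
Reactants: 1 1-bromo-4-methylpentane; 2 12-bromododecan-1-ol
Product: 4 16-methylheptadecan-1-ol, via 4-methylpentylmagnesium bromide 3 (not isolated)
Conditions: 1, Mg, THF, reflux (gives 3, 2.5 equiv); then 2, Li2CuCl4 (3 mol%), THF, −78 °C to rt; aq. NH4Cl
Reagents that add atoms: none
Why: Copper-catalysed sp3–sp3 cross-coupling of a Grignard reagent with a primary alkyl bromide (Kochi-type coupling) tolerates the free hydroxyl of an omega-bromo alkanol once a first equivalent of the Grignard reagent has turned it into the bromomagnesium alkoxide.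

Step 2
Reactants: 4 16-methylheptadecan-1-ol; 5 Meldrum's acid (2,2-dimethyl-1,3-dioxane-4,6-dione)
Product: 6 3-[(16-methylheptadecyl)oxy]-3-oxopropanoic acid (malonic acid mono ester)
Conditions: toluene, 100 °C
Reagents that add atoms: none
Why: Alcoholysis of Meldrum's acid opens the acylal ring with loss of acetone and should give the malonic half-ester cleanly, with no diester.

Step 3
Reactants: 7 methyl 2-hydroxybut-3-enoate (racemic)
Product: 8 methyl 2-(tert-butyldimethylsilyloxy)but-3-enoate
Conditions: TBSCl, imidazole, DMF, 0 °C to rt
Reagents that add atoms: tert-butyldimethylsilyl chloride, CC(C)(C)[Si](C)(C)Cl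
Why: Standard silylation of a secondary alcohol, which masks the future C3 oxygen through the carbonyl chemistry and the metathesis.

Step 4
Reactants: 8 methyl 2-(tert-butyldimethylsilyloxy)but-3-enoate
Product: 9 2-(tert-butyldimethylsilyloxy)but-3-enoic acid
Conditions: LiOH·H2O, THF–H2O, 0 °C; then cold dilute HCl to pH 3
Reagents that add atoms: lithium hydroxide, [Li+].[OH-] (its oxygen becomes the acid OH)
Why: Saponification of an unhindered methyl ester, in which hydroxide addition to the carbonyl should outrun alpha-deprotonation, so that the vinyl group stays out of conjugation and the secondary TBS ether survives a cold, brief acidification.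

Step 5
Reactants: 9 2-(tert-butyldimethylsilyloxy)but-3-enoic acid; 6 3-[(16-methylheptadecyl)oxy]-3-oxopropanoic acid
Product: 12 16-methylheptadecyl 4-(tert-butyldimethylsilyloxy)-3-oxohex-5-enoate, via acyl imidazolide 10 (not isolated), via acylmalonic half-ester 11 (not isolated)
Conditions: 9, CDI, THF, rt; added to the magnesium salt of 6 [6 (1.5 equiv), Mg(OEt)2 (0.75 equiv), THF, rt, evaporated], THF, rt; then cold 0.5 M HCl
Reagents that add atoms: 1,1'-carbonyldiimidazole, O=C(n1ccnc1)n1ccnc1 (its imidazolyl group is carried only by intermediate 10 and is lost again; 12 keeps no reagent atoms)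
Why: Decarboxylative Claisen condensation of a magnesium malonate half-ester with an acyl imidazolide (Masamune–Brooks reaction) acylates the chelated enolate under essentially neutral conditions, so the acidic allylic alpha-hydrogen of the acyl unit should stay untouched, and CO2 is lost on acidic work-up.

Step 6
Reactants: 12 16-methylheptadecyl 4-(tert-butyldimethylsilyloxy)-3-oxohex-5-enoate
Product: 13 16-methylheptadecyl 2-allyl-4-(tert-butyldimethylsilyloxy)-3-oxohex-5-enoate (mixture of diastereomers)
Conditions: allyl methyl carbonate (1.0 equiv), Pd(PPh3)4 (3 mol%), THF, rt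
Reagents that add atoms: allyl methyl carbonate, C=CCOC(=O)OC
Why: Tsuji–Trost allylation, in which the pi-allylpalladium methoxide deprotonates only the C–H between the two carbonyls, so mono-C-allylation should proceed without added base, the beta,gamma-unsaturated ketone is not isomerised, and the new centre forms unselectively because it is erased later.

Step 7
Reactants: 13 16-methylheptadecyl 2-allyl-4-(tert-butyldimethylsilyloxy)-3-oxohex-5-enoate
Product: 14 16-methylheptadecyl 3-(tert-butyldimethylsilyloxy)-2-oxocyclohex-4-ene-1-carboxylate (mixture of diastereomers)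
Conditions: second-generation Grubbs catalyst (H2IMes)(PCy3)Cl2Ru=CHPh (5 mol%), degassed CH2Cl2 (0.005 M), 40 °C
Reagents that add atoms: none
Why: The ruthenium benzylidene exchanges onto the unhindered allyl terminus, the new alkylidene adds across the vinyl group beside the silyloxy carbon to give a ruthenacyclobutane, and cycloreversion releases the ring alkene while ethene escapes and drives the reaction. The closest known reaction type is ring-closing metathesis of octa-1,7-dienes that carry carbonyl and silyl ether groups to cyclohexenes. The one ring closed is the six-membered carbocycle, formed by joining the two alkene carbons that become C4 and C5, which is the most favourable ring size for this reaction. No stereocentre is created; the centres at C1 and C3 are present as a mixture, every isomer can cyclise because the ring makes no demand on their relative configuration, and both are erased in step 8. The step needs ring closure to win over oligomerisation and over migration of either terminal alkene, which high dilution, neutral degassed conditions and two monosubstituted alkenes linked through four atoms should secure, while the alpha-substituted beta-keto ester is little enolised and should not tie up ruthenium. Should the ring alkene move into conjugation with the ketone afterwards, that isomer is still a beta-keto ester at C1 and step 8 would take it to the same arene.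

Step 8
Reactants: 14 16-methylheptadecyl 3-(tert-butyldimethylsilyloxy)-2-oxocyclohex-4-ene-1-carboxylate
Product: 18 16-methylheptadecyl 3-(tert-butyldimethylsilyloxy)-2-hydroxybenzoate, via alpha-phenylselanyl keto ester 15 (not isolated), via selenoxide 16 (not isolated), via cyclohexa-2,4-dienone tautomer 17 (not isolated)
Conditions: PhSeCl (1.1 equiv), pyridine (1.2 equiv), CH2Cl2, 0 °C; then 30% aq. H2O2 (2 equiv), 0 °C to rt
Reagents that add atoms: phenylselenenyl chloride, Cl[Se]c1ccccc1, and hydrogen peroxide, OO (the PhSe group and the selenoxide oxygen are carried only by intermediates 15 and 16; 18 keeps no reagent atoms)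
Why: alpha-Selenenylation of a beta-keto ester followed by selenoxide syn-elimination places the C1=C6 double bond (C6 holds the only beta-hydrogens), and the resulting cyclohexa-2,4-dienone should enolise at once by loss of the C3–H, so the C3 oxygen cannot be eliminated and both stereocentres vanish.

Step 9
Reactants: 18 16-methylheptadecyl 3-(tert-butyldimethylsilyloxy)-2-hydroxybenzoate
Product: 19 Gentiside D (16-methylheptadecyl 2,3-dihydroxybenzoate)
Conditions: TBAF (1.1 equiv), AcOH (1.1 equiv), THF, 0 °C
Reagents that add atoms: none
Why: Fluoride cleavage of an aryl silyl ether is fast at 0 °C, and the acetic acid buffer keeps the long-chain ester and the air-sensitive catechol away from free phenoxide.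

**Compound list**

1 | 1-bromo-4-methylpentane | CC(C)CCCBr | starting material
2 | 12-bromododecan-1-ol | OCCCCCCCCCCCCBr | starting material
3 | 4-methylpentylmagnesium bromide (formed in the flask, not isolated) | CC(C)CCC[Mg]Br | intermediate
4 | 16-methylheptadecan-1-ol | CC(C)CCCCCCCCCCCCCCCO | intermediate
5 | Meldrum's acid (2,2-dimethyl-1,3-dioxane-4,6-dione) | CC1(C)OC(=O)CC(=O)O1 | starting material
6 | 3-[(16-methylheptadecyl)oxy]-3-oxopropanoic acid | CC(C)CCCCCCCCCCCCCCCOC(=O)CC(=O)O | intermediate
7 | methyl 2-hydroxybut-3-enoate (racemic) | COC(=O)C(O)C=C | starting material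
8 | methyl 2-(tert-butyldimethylsilyloxy)but-3-enoate (racemic) | COC(=O)C(O[Si](C)(C)C(C)(C)C)C=C | intermediate
9 | 2-(tert-butyldimethylsilyloxy)but-3-enoic acid (racemic) | OC(=O)C(O[Si](C)(C)C(C)(C)C)C=C | intermediate
10 | 1-[2-(tert-butyldimethylsilyloxy)but-3-enoyl]imidazole (formed in the flask, not isolated) | C=CC(O[Si](C)(C)C(C)(C)C)C(=O)n1ccnc1 | intermediate
11 | 2-{[(16-methylheptadecyl)oxy]carbonyl}-4-(tert-butyldimethylsilyloxy)-3-oxohex-5-enoic acid (formed in the flask as its magnesium chelate, not isolated) | CC(C)CCCCCCCCCCCCCCCOC(=O)C(C(=O)O)C(=O)C(O[Si](C)(C)C(C)(C)C)C=C | intermediate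
12 | 16-methylheptadecyl 4-(tert-butyldimethylsilyloxy)-3-oxohex-5-enoate (racemic) | CC(C)CCCCCCCCCCCCCCCOC(=O)CC(=O)C(O[Si](C)(C)C(C)(C)C)C=C | intermediate
13 | 16-methylheptadecyl 2-allyl-4-(tert-butyldimethylsilyloxy)-3-oxohex-5-enoate (mixture of diastereomers) | CC(C)CCCCCCCCCCCCCCCOC(=O)C(CC=C)C(=O)C(O[Si](C)(C)C(C)(C)C)C=C | intermediate
14 | 16-methylheptadecyl 3-(tert-butyldimethylsilyloxy)-2-oxocyclohex-4-ene-1-carboxylate (mixture of diastereomers) | CC(C)CCCCCCCCCCCCCCCOC(=O)C1CC=CC(O[Si](C)(C)C(C)(C)C)C1=O | intermediate
15 | 16-methylheptadecyl 3-(tert-butyldimethylsilyloxy)-2-oxo-1-(phenylselanyl)cyclohex-4-ene-1-carboxylate (formed in the flask, not isolated) | CC(C)CCCCCCCCCCCCCCCOC(=O)C1([Se]c2ccccc2)CC=CC(O[Si](C)(C)C(C)(C)C)C1=O | intermediate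
16 | 16-methylheptadecyl 3-(tert-butyldimethylsilyloxy)-2-oxo-1-(phenylseleninyl)cyclohex-4-ene-1-carboxylate (formed in the flask, not isolated) | CC(C)CCCCCCCCCCCCCCCOC(=O)C1([Se](=O)c2ccccc2)CC=CC(O[Si](C)(C)C(C)(C)C)C1=O | intermediate
17 | 16-methylheptadecyl 5-(tert-butyldimethylsilyloxy)-6-oxocyclohexa-1,3-diene-1-carboxylate (formed in the flask, not isolated) | CC(C)CCCCCCCCCCCCCCCOC(=O)C1=CC=CC(O[Si](C)(C)C(C)(C)C)C1=O | intermediate
18 | 16-methylheptadecyl 3-(tert-butyldimethylsilyloxy)-2-hydroxybenzoate | CC(C)CCCCCCCCCCCCCCCOC(=O)c1cccc(O[Si](C)(C)C(C)(C)C)c1O | intermediate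
19 | Gentiside D (16-methylheptadecyl 2,3-dihydroxybenzoate) | CC(C)CCCCCCCCCCCCCCCOC(=O)c1cccc(O)c1O | target

**Step count and risks**

Total step count: 9. Longest linear sequence: 7 steps (steps 1, 2, 5, 6, 7, 8, 9; the arm through steps 3 and 4 is equally long).

Steps most likely to fail:

Step 7. The catalyst may be held back by chelation to the 1,3-dicarbonyl unit, or the vinyl group may migrate into conjugation with the ketone before the ring closes. The fallback takes the ketone out of play during the metathesis. It sets out from 13: NaBH4 (MeOH–THF, −40 °C) should give the beta-hydroxy ester 16-methylheptadecyl 2-allyl-4-(tert-butyldimethylsilyloxy)-3-hydroxyhex-5-enoate F1, which has neither an enolisable 1,3-dicarbonyl nor a beta,gamma-unsaturated ketone. Ring-closing metathesis of this diene with the same catalyst should give 16-methylheptadecyl 3-(tert-butyldimethylsilyloxy)-2-hydroxycyclohex-4-ene-1-carboxylate F2. Oxidation with Dess–Martin periodinane (NaHCO3, CH2Cl2, 0 °C) would bring the route back at 14.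

Step 8. The selenium electrophile may add across the ring alkene instead of reacting at C1, or the peroxide may over-oxidise the phenol. The fallback moves the oxidation from the C1–C6 bond to the C3 carbinol. It sets out from 14: HF·pyridine buffered with pyridine (THF, 0 °C) should free the ketol 16-methylheptadecyl 3-hydroxy-2-oxocyclohex-4-ene-1-carboxylate F3. Swern oxidation ((COCl)2, DMSO, CH2Cl2, −78 °C, then Et3N, to rt) should give 16-methylheptadecyl 2,3-dioxocyclohex-4-ene-1-carboxylate F4, a non-aromatic tautomer of the catechol. Triethylamine in the same flask shifts its C1 and C6 protons, so the fallback comes back to the route at 19 and bypasses steps 8 and 9.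

Step 5. C-acylation of the chelated magnesium malonate by the hindered, alpha-branched acyl imidazolide may be so slow that simple decarboxylation to the acetate ester wins. The fallback makes the C1–C2 bond by enolate acylation with the allyl group already in place. It sets out from 4 (and uses imidazolide 10 as before): esterification with commercial pent-4-enoic acid (EDC·HCl, DMAP, CH2Cl2, rt) should give 16-methylheptadecyl pent-4-enoate F5. Its lithium enolate (LiN(SiMe3)2, THF, −78 °C; two equivalents of enolate, one serving as base for the product and recovered as F5) would be acylated by 10. The fallback comes back to the route at 13, so that 6, 12 and steps 2 and 6 drop out.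

**Further compounds**

F1 | step 7 | 16-methylheptadecyl 2-allyl-4-(tert-butyldimethylsilyloxy)-3-hydroxyhex-5-enoate | CC(C)CCCCCCCCCCCCCCCOC(=O)C(CC=C)C(O)C(O[Si](C)(C)C(C)(C)C)C=C
F2 | step 7 | 16-methylheptadecyl 3-(tert-butyldimethylsilyloxy)-2-hydroxycyclohex-4-ene-1-carboxylate | CC(C)CCCCCCCCCCCCCCCOC(=O)C1CC=CC(O[Si](C)(C)C(C)(C)C)C1O
F3 | step 8 | 16-methylheptadecyl 3-hydroxy-2-oxocyclohex-4-ene-1-carboxylate | CC(C)CCCCCCCCCCCCCCCOC(=O)C1CC=CC(O)C1=O
F4 | step 8 | 16-methylheptadecyl 2,3-dioxocyclohex-4-ene-1-carboxylate | CC(C)CCCCCCCCCCCCCCCOC(=O)C1CC=CC(=O)C1=O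
F5 | step 5 | 16-methylheptadecyl pent-4-enoate | CC(C)CCCCCCCCCCCCCCCOC(=O)CCC=C
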